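# Proposed synthesis of (−)-epigallocatechin 3-O-gallate-(4β→6)-(+)-gallocatechin (CNP0271447.2)

## Analysis of the target

The target (33) is a B-type prodelphinidin dimer. Its upper unit is (−)-epigallocatechin 3-O-gallate (benzo ring A, pendant pyrogallol ring B, pyran ring C). Upper C4 is bonded to C6 of a (+)-gallocatechin lower unit (benzo ring D, pendant ring E, pyran ring F).

There are five stereocentres. Upper C2 (R) and C3 (R) are cis, and the ring D substituent at C4 (S) is trans to both (the 4β arrangement). Lower C2 (R) and C3 (S) are trans.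

Thirteen phenolic hydroxyls in three pyrogallol and two phloroglucinol-type rings make the free compound sensitive to air and base. The gallate ester is base-labile, the C4–C6 interflavan bond is cleaved by acid, and the benzylic C2–O bonds can epimerise.

Three things make the synthesis hard: the 4→6 link must be formed rather than the electronically preferred 4→8 link, C4 must be set trans to the C3 oxygen, and the upper C3 hydroxyl must be acylated while the lower one stays free.

The strategy rests on one feature of ring A. Its carbon C8a carries the ring C oxygen O1, so C4a and C8a can be the two carbons of a cyclic enol ether derived from a six-membered lactone that already contains C2, C3 and C4. The remaining ring A carbons C5–C8, oxygenated at C5 and C7, then correspond to a masked acetoacetyl chain attached at C8a.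

## Retrosynthetic reasoning

**33 from 32.** All thirteen phenols and the lower C3 hydroxyl are masked as benzyl ethers, removed together in the last step. The same hydrogenolysis removes a bromine at C8 of ring D. That bromine is a spectator carried from the lower-unit synthesis: it blocks the more reactive C8 so that C6 can be functionalised, and it leaves ring D without a free position in every later step.

**32 from 30 and 31.** The ester C–O bond is cut. Alcohol 30 has a single free hydroxyl, so acylation with the protected gallic acid 31 needs no selectivity between the two C3 oxygens.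

**30 from 29 from 28.** The C3 hydroxyl is released from its silyl ether after the two ring A phenols of 28 have been benzylated. The silyl group is orthogonal to benzyl and comes off with fluoride, which spares the acid-labile interflavan bond.

**28 from 25 (the key disconnection).** Ring A is opened at C4a–C5. This leaves dihydropyran 25, whose endocyclic enol ether supplies C4a and C8a and whose dioxinone side chain supplies C5–C8. The cut is placed here because O1 stays tied up in ring C. A triketide chain with a free oxygen at that position would close to a 4-hydroxy-2-pyranone instead of an arene. The forward reaction has to form one C–C bond and aromatise. It creates no stereocentre, so C2, C3 and C4 can all be settled earlier on a saturated ring.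

**25 from 23 and 24 (made from 18).** The C8–C8a bond is cut between the enol carbon and the dioxinone methylene. A palladium-catalysed coupling of ketene acetal phosphate 23 with organozinc 24 places the double bond regiospecifically inside the ring. Dehydration of a lactol could not guarantee this.

**23 from 21, and 21 from 10 and 19 (made from 15).** The enol phosphate comes from lactone 21. The C4–C6 bond between the units is cut next, leading to unsaturated lactone 10 and the C6 organometallic 19. The conjugate addition must deliver the aryl group trans to the C5 silyloxy group of 10, which fixes C4.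

**10 from 9, 7, 6, 5, and 5 from 1 and 2.** The silyl ether replaces the acetal that is needed for the allylboration. The unsaturated lactone 7 is opened at its ring double bond to acrylate 6 (ring-closing metathesis forward). The C–C bond between the two carbinol carbons is then cut to aldehyde 1 and allyl ether 2. A single reagent-controlled alkoxyallylboration sets both upper stereocentres, syn to each other, in one step.

**15 from 14, 13, 12, 11.** The lower unit is taken from the chiral pool. Perbenzylation, bromination at the more nucleophilic C8 and iodination at the only position left (C6) give a dihalide whose iodide alone undergoes halogen–metal exchange.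

**18 from 16.** The chloromethyl dioxinone arises by γ-functionalisation of the commercial dioxinone.

## Alternatives that were turned down

**Alternative 1:** Lower pyran ring F would be cut at C4–C4a. This leads back to aryl propargyl ether A2, in which ring D is still a symmetrical 2,6-dibenzyloxy-4-aryloxyphenyl group on upper C4 and the lower C2 stereocentre is the propargylic carbon. In the forward direction Ph3PAuNTf2 would activate the terminal alkyne, and one of the two equivalent ortho carbons of ring D would attack it in a 6-endo-dig hydroarylation to give flav-3-ene A1.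
- **For:** Gold-catalysed cyclisation of aryl propargyl ethers to 2H-chromenes is established, so this key step is less risky than an untested arene construction. The symmetry of ring D in A2 settles the 4→6 connectivity without a blocking group, which is better than the chosen route. A1 is only a hydroboration–oxidation and a hydrogenolysis from the target, a shorter end-game than the chosen one.
- **Against:** A2 presupposes the complete galloylated upper unit with its C4–aryl bond, so the difficult half of the molecule is only pushed back. The stereogenic carbon of A2 is benzylic to a trialkoxyphenyl ring, propargylic and attached to an aryloxy leaving group, so ionisation at the cationic monovalent gold centre (or already during ether formation) threatens the lower C2 configuration. The ring F hydroxyl must afterwards be introduced on A1 trans to the C2 aryl group by a borane in the presence of the gallate ester.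
- **Comparison:** The chosen strategy gives up the automatic regiochemistry and the short end-game. In return, every stereocentre is either bought with the lower unit or set on a rigid lactone, and none is later exposed to a cation-forming catalyst.

**Alternative 2:** Ring D would be split into cyclobutenone A4, carrying the upper flavan at its C2, and siloxyalkyne A5, carrying the future C2–C4 chain of the lower unit. Heating would open A4 to a vinylketene, which adds to A5 in a [2+2] sense, reopens and closes by 6π-electrocyclisation to phenol A3. This forms C4a–C8a, C5–C6 and C8–C8a of ring D.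
- **For:** Benzannulation of cyclobutenones with ynol ethers is a known reaction type, and the step is highly convergent. The substitution pattern of ring D, including the 4→6 link, follows from the regiochemistry of the annulation with no blocking group. On these points it equals or exceeds the chosen route.
- **Against:** A4 is the silyl enol ether of a 2-substituted cyclobutane-1,3-dione bearing a bulky secondary flavanyl group, a fragile and hindered compound that is itself hard to prepare. A3 emerges with three differently protected oxygens on ring D and an open chain. Ring F must still be closed by displacement with inversion at a benzylic carbinol, and the silyl ethers must be exchanged for benzyl ethers before galloylation and hydrogenolysis.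
- **Comparison:** That end-game is at least twice as long as the four steps after the chosen key step and uses more protecting-group classes. The chosen route keeps the lower unit intact from the chiral pool.

**Alternative 3:** Upper ring C would be opened at O1–C8a, giving bromoarene carbinol A7 with C2, C3 and C4 on an open chain. CuI with 3,4,7,8-tetramethyl-1,10-phenanthroline and Cs2CO3 would join the C2 alkoxide to the brominated ring A carbon with retention at C2, giving A6.
- **For:** Copper-catalysed intramolecular O-arylation is well precedented for chromans, so the ring closure is safer than the chosen key step. A6 arrives fully benzylated (it is the bromine-free counterpart of 29), which saves the phenol benzylation.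
- **Against:** The three contiguous stereocentres of A7 include a diarylmethine carbon between two electron-rich rings, and they must be set without a ring to relay stereocontrol. The aryl bromide is ortho to that bulky carbon. Under carbonate base at elevated temperature the silyl group can migrate from O3 to O2, after which the C3 alkoxide would close a five-membered dihydrobenzofuran. The 4→6 problem is left exactly where it is in the chosen route.
- **Comparison:** The chosen strategy takes more risk in the ring-forming event. It sets C4 by addition to a cyclic acceptor whose two existing substituents direct the same face.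

Key step: step 14

## Route

Remark on the chemistry: the lower unit is (2R,3S), the configuration of (+)-gallocatechin, so this enantiomer is the starting material. Compounds 1, 2 and 31 are taken as purchasable building blocks.

Abbreviations used in names: Ar = 3,4,5-tris(benzyloxy)phenyl; Bn = benzyl; TBS = tert-butyldimethylsilyl; D* = (2R,3S)-3,5,7-tris(benzyloxy)-8-bromo-2-Ar-chroman-6-yl (the protected, C8-brominated lower unit bonded through C6).

**Step 1**
Reactants: 1 3,4,5-tris(benzyloxy)benzaldehyde; 2 allyl methoxymethyl ether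
Product: 5 (1R,2R)-2-(methoxymethoxy)-1-Ar-but-3-en-1-ol, via allylborane 3 (not isolated), via borinate ester 4 (not isolated)
Conditions: 2, s-BuLi, THF, −78 °C; (−)-Ipc2BOMe; BF3·OEt2; 1, −78 → 25 °C; NaOH, H2O2
Reagents that add atoms: none
Why: Brown alkoxyallylboration; the (Z)-γ-alkoxyallylborane reacts through a chair transition state, so the Z geometry should give the syn relationship, and the isopinocampheyl groups derived from (+)-α-pinene should direct attack to the si face of the aldehyde, making both new centres R.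

**Step 2**
Reactants: 5 (1R,2R)-2-(methoxymethoxy)-1-Ar-but-3-en-1-ol
Product: 6 (1R,2R)-2-(methoxymethoxy)-1-Ar-but-3-en-1-yl prop-2-enoate
Conditions: acryloyl chloride, Et3N, DMAP (cat.), CH2Cl2, 0 °C
Reagents that add atoms: acryloyl chloride, C=CC(=O)Cl
Why: DMAP-catalysed O-acylation of the only free hydroxyl; the stereocentres are not involved.

**Step 3**
Reactants: 6 (1R,2R)-2-(methoxymethoxy)-1-Ar-but-3-en-1-yl prop-2-enoate
Product: 7 (5R,6R)-5-(methoxymethoxy)-6-Ar-5,6-dihydro-2H-pyran-2-one
Conditions: second-generation Grubbs catalyst [(H2IMes)(PCy3)Cl2Ru=CHPh] (5 mol %), CH2Cl2, 40 °C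
Reagents that add atoms: none
Why: Ring-closing metathesis of an acrylate with an allylic ether is a standard entry to 6-substituted 5,6-dihydropyran-2-ones; loss of ethylene drives it and the syn diol pattern becomes the cis-5,6 relationship.

**Step 4**
Reactants: 7 (5R,6R)-5-(methoxymethoxy)-6-Ar-5,6-dihydro-2H-pyran-2-one
Product: 9 (5R,6R)-5-hydroxy-6-Ar-5,6-dihydro-2H-pyran-2-one, via bromomethyl ether 8 (not isolated)
Conditions: Me2BBr, CH2Cl2, −78 °C; then NaHCO3, H2O, THF, 0 °C
Reagents that add atoms: none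
Why: Lewis-acid cleavage of a methoxymethyl ether (Guindon conditions) at −78 °C should spare aryl benzyl ethers and the lactone; the cold, near-neutral work-up is chosen to avoid ring contraction of the hydroxy lactone to a butenolide.

**Step 5**
Reactants: 9 (5R,6R)-5-hydroxy-6-Ar-5,6-dihydro-2H-pyran-2-one
Product: 10 (5R,6R)-5-[(tert-butyldimethylsilyl)oxy]-6-Ar-5,6-dihydro-2H-pyran-2-one
Conditions: t-BuMe2SiOTf, 2,6-lutidine, CH2Cl2, −78 → 0 °C
Reagents that add atoms: tert-butyldimethylsilyl triflate, CC(C)(C)[Si](C)(C)OS(=O)(=O)C(F)(F)F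
Why: Silylation of a secondary alcohol with a silyl triflate and a hindered base, which is too weak to open or isomerise the lactone.

**Step 6**
Reactants: 11 (+)-gallocatechin
Product: 12 (2R,3S)-5,7-bis(benzyloxy)-2-Ar-chroman-3-ol
Conditions: BnBr, K2CO3, DMF, 25 °C, Ar
Reagents that add atoms: benzyl bromide, BrCc1ccccc1
Why: Williamson etherification of the five phenols; carbonate does not deprotonate the secondary alcohol, and exclusion of air protects the pyrogallol ring.

**Step 7**
Reactants: 12 (2R,3S)-5,7-bis(benzyloxy)-2-Ar-chroman-3-ol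
Product: 13 (2R,3S)-3,5,7-tris(benzyloxy)-2-Ar-chromane
Conditions: NaH, BnBr, Bu4NI (cat.), DMF, 0 → 25 °C
Reagents that add atoms: benzyl bromide, BrCc1ccccc1
Why: Williamson etherification of the remaining secondary alcohol; with all phenols capped there is no pathway for base-induced epimerisation at C2.

**Step 8**
Reactants: 13 (2R,3S)-3,5,7-tris(benzyloxy)-2-Ar-chromane
Product: 14 (2R,3S)-3,5,7-tris(benzyloxy)-8-bromo-2-Ar-chromane
Conditions: N-bromosuccinimide (1.0 equiv), CH2Cl2, −20 → 0 °C, dark
Reagents that add atoms: N-bromosuccinimide, O=C1CCC(=O)N1Br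
Why: Electrophilic aromatic bromination; in 5,7-dialkoxychromans C8 is the most nucleophilic position, so one equivalent should brominate there selectively.

**Step 9**
Reactants: 14 (2R,3S)-3,5,7-tris(benzyloxy)-8-bromo-2-Ar-chromane
Product: 15 (2R,3S)-3,5,7-tris(benzyloxy)-8-bromo-6-iodo-2-Ar-chromane
Conditions: N-iodosuccinimide, CF3CO2H (cat.), CH2Cl2/MeCN, 0 → 25 °C
Reagents that add atoms: N-iodosuccinimide, O=C1CCC(=O)N1I
Why: Electrophilic aromatic iodination at C6, the only unsubstituted position left on the still strongly activated ring D.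

**Step 10**
Reactants: 16 2,2,6-trimethyl-4H-1,3-dioxin-4-one
Product: 18 6-(chloromethyl)-2,2-dimethyl-4H-1,3-dioxin-4-one, via lithium dienolate 17 (not isolated)
Conditions: LiN(i-Pr)2, THF, −78 °C; C2Cl6, −78 → −50 °C
Reagents that add atoms: hexachloroethane, ClC(Cl)(Cl)C(Cl)(Cl)Cl
Why: Kinetic γ-deprotonation gives the dienolate, which is chlorinated at the γ-carbon by a positive-chlorine donor; this is the established preparation of the chloromethyl dioxinone.

**Step 11**
Reactants: 15 (2R,3S)-3,5,7-tris(benzyloxy)-8-bromo-6-iodo-2-Ar-chromane; 10 (5R,6R)-5-[(tert-butyldimethylsilyl)oxy]-6-Ar-5,6-dihydro-2H-pyran-2-one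
Product: 21 (4R,5R,6R)-5-[(tert-butyldimethylsilyl)oxy]-4-D*-6-Ar-tetrahydro-2H-pyran-2-one, via arylmagnesium chloride 19 (not isolated), via silyl ketene acetal 20 (not isolated)
Conditions: 15 (1.3 equiv), i-PrMgCl·LiCl, THF, −20 °C; CuBr·SMe2 (20 mol %), Me3SiCl, 10, −78 → −30 °C; aq. NH4Cl
Reagents that add atoms: none
Why: Iodine–magnesium exchange (iodide far faster than bromide) followed by copper-catalysed, silyl-chloride-accelerated 1,4-addition to the unsaturated lactone; the aryl group should enter anti to the pseudoaxial C5 silyloxy group of the half-chair, which places it trans to both existing substituents and sets C4 as R.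

**Step 12**
Reactants: 21 (4R,5R,6R)-5-[(tert-butyldimethylsilyl)oxy]-4-D*-6-Ar-tetrahydro-2H-pyran-2-one
Product: 23 (2R,3R,4R)-3-[(tert-butyldimethylsilyl)oxy]-4-D*-2-Ar-3,4-dihydro-2H-pyran-6-yl diphenyl phosphate, via potassium enolate 22 (not isolated)
Conditions: KN(SiMe3)2, THF/DMPU, −78 °C; (PhO)2P(O)Cl
Reagents that add atoms: diphenyl chlorophosphate, O=P(Cl)(Oc1ccccc1)Oc1ccccc1
Why: O-phosphorylation of a lactone enolate gives the ketene acetal phosphate; the only acidic protons are at the lactone α-carbon and no stereocentre is adjacent to the enolate.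

**Step 13**
Reactants: 23 (2R,3R,4R)-3-[(tert-butyldimethylsilyl)oxy]-4-D*-2-Ar-3,4-dihydro-2H-pyran-6-yl diphenyl phosphate; 18 6-(chloromethyl)-2,2-dimethyl-4H-1,3-dioxin-4-one
Product: 25 6-{[(2R,3R,4R)-3-[(tert-butyldimethylsilyl)oxy]-4-D*-2-Ar-3,4-dihydro-2H-pyran-6-yl]methyl}-2,2-dimethyl-4H-1,3-dioxin-4-one, via organozinc chloride 24 (not isolated)
Conditions: 18, Zn dust, LiCl, THF, 25 °C; then 23, Pd(PPh3)4 (5 mol %), THF, 25–40 °C
Reagents that add atoms: none
Why: Negishi coupling of a lactone-derived ketene acetal phosphate with an allyl-type organozinc (a vinylogous Reformatsky reagent) under zerovalent palladium; bond formation at the γ-carbon keeps the dioxinone conjugated, the neutral conditions should leave the skipped diene unisomerised, and the hindered electron-rich aryl bromide should not undergo oxidative addition at this temperature.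

**Step 14**
Reactants: 25 6-{[(2R,3R,4R)-3-[(tert-butyldimethylsilyl)oxy]-4-D*-2-Ar-3,4-dihydro-2H-pyran-6-yl]methyl}-2,2-dimethyl-4H-1,3-dioxin-4-one
Product: 28 (2R,3R)-3-[(tert-butyldimethylsilyl)oxy]-4β-D*-2-Ar-chromane-5,7-diol (2,3-cis and 3,4-trans), via acylketene 26 (not isolated), via cyclohexadienone 27 (not isolated)
Conditions: toluene (0.005 M), 110 °C, Ar, base-washed glassware
Reagents that add atoms: none
Why: Proposed new method: heating the dioxinone should trigger the usual retro-[4+2] loss of acetone to acylketene 26, whose C7 ketone enolises toward the doubly activated C8 methylene so that the ketene C5=C6, the enol C7=C8 and the enol ether C8a=C4a form a dienylketene; thermal 6π-electrocyclisation (equivalently a 6-(enolendo)-exo-dig C-acylation of the enol ether β-carbon by the ketene carbon) then forms C4a–C5 and closes the six-membered carbocycle as cyclohexadienone 27, which tautomerises irreversibly to the phloroglucinol-type ring A. The closest known reaction types are dioxinone thermolysis with intramolecular capture of the acylketene, the aromatisation of diketo-dioxinones to resorcylates and the closing 6π-electrocyclisation of the Danheiser benzannulation, but ring formation by C-acylation of a cyclic enol ether has no direct precedent. No stereocentre is created, and C2, C3 and C4 are untouched because C4a only passes through a transient sp3 state on its way to an arene carbon. The selectivity needed is C-acylation at C4a over every other fate of the ketene: closure to a 4-hydroxy-2-pyranone is impossible because O1 is already part of ring C, the hetero-Diels–Alder mode usual for acylketenes and enol ethers would require an oxetane because only one carbon separates the partners, and ring D offers no free position since C8 carries bromine. The enol geometry at C7=C8 is not fixed but equilibrates through the keto form, and only the isomer that places C5 over C4a can react; C8 is cis to the C4a hydrogen on the endocyclic double bond, so the chain folds over the unhindered side. If the enol ether double bond drifts into conjugation with the C7 ketone, the same dienol remains reachable from the resulting vinylogous ester, so that shift should delay the closure and not divert it. High dilution suppresses capture of 26 by the phenols of 28.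

**Step 15**
Reactants: 28 (2R,3R)-3-[(tert-butyldimethylsilyl)oxy]-4β-D*-2-Ar-chromane-5,7-diol
Product: 29 (2R,3R)-5,7-bis(benzyloxy)-3-[(tert-butyldimethylsilyl)oxy]-4β-D*-2-Ar-chromane
Conditions: BnBr, K2CO3, Bu4NI (cat.), DMF, 25 °C
Reagents that add atoms: benzyl bromide, BrCc1ccccc1
Why: Williamson etherification of the two new phenols, which puts ring A in the same protected form as the rest of the molecule.

**Step 16**
Reactants: 29 (2R,3R)-5,7-bis(benzyloxy)-3-[(tert-butyldimethylsilyl)oxy]-4β-D*-2-Ar-chromane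
Product: 30 (2R,3R)-5,7-bis(benzyloxy)-4β-D*-2-Ar-chroman-3-ol
Conditions: Bu4NF, AcOH, THF, 0 → 25 °C
Reagents that add atoms: none
Why: Fluoride cleavage of the silyl ether; buffering with acetic acid keeps the medium near neutral, and no acid that could cleave the interflavan bond is involved.

**Step 17**
Reactants: 30 (2R,3R)-5,7-bis(benzyloxy)-4β-D*-2-Ar-chroman-3-ol; 31 3,4,5-tris(benzyloxy)benzoic acid
Product: 32 (2R,3R)-5,7-bis(benzyloxy)-4β-D*-2-Ar-chroman-3-yl 3,4,5-tris(benzyloxy)benzoate
Conditions: DCC, DMAP, CH2Cl2, 25 °C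
Reagents that add atoms: none
Why: Steglich esterification of the single free hydroxyl; the axial, flanked alcohol calls for DMAP catalysis and excess acid, and acylation proceeds with retention at C3.

**Step 18**
Reactants: 32 (2R,3R)-5,7-bis(benzyloxy)-4β-D*-2-Ar-chroman-3-yl 3,4,5-tris(benzyloxy)benzoate
Product: 33 (2R,3R,4S)-5,7-dihydroxy-4-[(2R,3S)-3,5,7-trihydroxy-2-(3,4,5-trihydroxyphenyl)chroman-6-yl]-2-(3,4,5-trihydroxyphenyl)chroman-3-yl 3,4,5-trihydroxybenzoate
Conditions: H2 (1 atm), Pd(OH)2/C, Et3N (1.1 equiv), THF/MeOH, 25 °C; filtration under Ar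
Reagents that add atoms: none
Why: Catalytic hydrogenolysis of fourteen benzyl ethers and of the aryl C–Br bond in one operation; the amine traps HBr so that the free polyphenol is never exposed to acid, and the ester and the C2–O bonds are expected to survive.

## Compound list

1 | 3,4,5-tris(benzyloxy)benzaldehyde | O=Cc1cc(OCc2ccccc2)c(OCc2ccccc2)c(OCc2ccccc2)c1 | starting material
2 | allyl methoxymethyl ether | C=CCOCOC | starting material
3 | [(Z)-3-(methoxymethoxy)prop-2-en-1-yl]bis(isopinocampheyl)borane, isopinocampheyl groups from (+)-α-pinene | COCO/C=C\CB([C@@H]1C[C@@H]2C[C@@H](C2(C)C)[C@H]1C)[C@@H]1C[C@@H]2C[C@@H](C2(C)C)[C@H]1C | intermediate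
4 | bis(isopinocampheyl)borinate ester of alcohol 5 | C=C[C@@H](OCOC)[C@@H](c1cc(OCc2ccccc2)c(OCc2ccccc2)c(OCc2ccccc2)c1)OB([C@@H]1C[C@@H]2C[C@@H](C2(C)C)[C@H]1C)[C@@H]1C[C@@H]2C[C@@H](C2(C)C)[C@H]1C | intermediate
5 | (1R,2R)-2-(methoxymethoxy)-1-[3,4,5-tris(benzyloxy)phenyl]but-3-en-1-ol | C=C[C@@H](OCOC)[C@@H](c1cc(OCc2ccccc2)c(OCc2ccccc2)c(OCc2ccccc2)c1)O | intermediate
6 | (1R,2R)-2-(methoxymethoxy)-1-[3,4,5-tris(benzyloxy)phenyl]but-3-en-1-yl prop-2-enoate | C=C[C@@H](OCOC)[C@@H](c1cc(OCc2ccccc2)c(OCc2ccccc2)c(OCc2ccccc2)c1)OC(=O)C=C | intermediate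
7 | (5R,6R)-5-(methoxymethoxy)-6-[3,4,5-tris(benzyloxy)phenyl]-5,6-dihydro-2H-pyran-2-one | O=C1C=C[C@@H](OCOC)[C@@H](c2cc(OCc3ccccc3)c(OCc3ccccc3)c(OCc3ccccc3)c2)O1 | intermediate
8 | (5R,6R)-5-(bromomethoxy)-6-[3,4,5-tris(benzyloxy)phenyl]-5,6-dihydro-2H-pyran-2-one | O=C1C=C[C@@H](OCBr)[C@@H](c2cc(OCc3ccccc3)c(OCc3ccccc3)c(OCc3ccccc3)c2)O1 | intermediate
9 | (5R,6R)-5-hydroxy-6-[3,4,5-tris(benzyloxy)phenyl]-5,6-dihydro-2H-pyran-2-one | O=C1C=C[C@@H](O)[C@@H](c2cc(OCc3ccccc3)c(OCc3ccccc3)c(OCc3ccccc3)c2)O1 | intermediate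
10 | (5R,6R)-5-[(tert-butyldimethylsilyl)oxy]-6-[3,4,5-tris(benzyloxy)phenyl]-5,6-dihydro-2H-pyran-2-one | O=C1C=C[C@@H](O[Si](C)(C)C(C)(C)C)[C@@H](c2cc(OCc3ccccc3)c(OCc3ccccc3)c(OCc3ccccc3)c2)O1 | intermediate
11 | (+)-gallocatechin, (2R,3S) | O[C@H]1Cc2c(O)cc(O)cc2O[C@@H]1c1cc(O)c(O)c(O)c1 | starting material
12 | (2R,3S)-5,7-bis(benzyloxy)-2-[3,4,5-tris(benzyloxy)phenyl]chroman-3-ol | O[C@H]1Cc2c(OCc3ccccc3)cc(OCc3ccccc3)cc2O[C@@H]1c1cc(OCc3ccccc3)c(OCc3ccccc3)c(OCc3ccccc3)c1 | intermediate
13 | (2R,3S)-3,5,7-tris(benzyloxy)-2-[3,4,5-tris(benzyloxy)phenyl]chromane | O(Cc3ccccc3)[C@H]1Cc2c(OCc3ccccc3)cc(OCc3ccccc3)cc2O[C@@H]1c1cc(OCc3ccccc3)c(OCc3ccccc3)c(OCc3ccccc3)c1 | intermediate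
14 | (2R,3S)-3,5,7-tris(benzyloxy)-8-bromo-2-[3,4,5-tris(benzyloxy)phenyl]chromane | O(Cc3ccccc3)[C@H]1Cc2c(OCc3ccccc3)cc(OCc3ccccc3)c(Br)c2O[C@@H]1c1cc(OCc3ccccc3)c(OCc3ccccc3)c(OCc3ccccc3)c1 | intermediate
15 | (2R,3S)-3,5,7-tris(benzyloxy)-8-bromo-6-iodo-2-[3,4,5-tris(benzyloxy)phenyl]chromane | O(Cc3ccccc3)[C@H]1Cc2c(OCc3ccccc3)c(I)c(OCc3ccccc3)c(Br)c2O[C@@H]1c1cc(OCc3ccccc3)c(OCc3ccccc3)c(OCc3ccccc3)c1 | intermediate
16 | 2,2,6-trimethyl-4H-1,3-dioxin-4-one | CC1=CC(=O)OC(C)(C)O1 | starting material
17 | lithium 2,2-dimethyl-6-methylidene-6H-1,3-dioxin-4-olate | [Li+].C=C1C=C([O-])OC(C)(C)O1 | intermediate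
18 | 6-(chloromethyl)-2,2-dimethyl-4H-1,3-dioxin-4-one | ClCC1=CC(=O)OC(C)(C)O1 | intermediate
19 | [(2R,3S)-3,5,7-tris(benzyloxy)-8-bromo-2-[3,4,5-tris(benzyloxy)phenyl]chroman-6-yl]magnesium chloride | O(Cc3ccccc3)[C@H]1Cc2c(OCc3ccccc3)c([Mg]Cl)c(OCc3ccccc3)c(Br)c2O[C@@H]1c1cc(OCc3ccccc3)c(OCc3ccccc3)c(OCc3ccccc3)c1 | intermediate
20 | trimethylsilyl ketene acetal of lactone 21 [(2R,3R,4R)-3-(TBS-oxy)-4-D*-2-Ar-6-(trimethylsilyloxy)-3,4-dihydro-2H-pyran] | C[Si](C)(C)OC1=C[C@H](c2c(OCc3ccccc3)c(Br)c4c(c2OCc3ccccc3)C[C@H](OCc3ccccc3)[C@@H](c2cc(OCc3ccccc3)c(OCc3ccccc3)c(OCc3ccccc3)c2)O4)[C@@H](O[Si](C)(C)C(C)(C)C)[C@@H](c2cc(OCc3ccccc3)c(OCc3ccccc3)c(OCc3ccccc3)c2)O1 | intermediate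
21 | (4R,5R,6R)-5-[(tert-butyldimethylsilyl)oxy]-4-D*-6-Ar-tetrahydro-2H-pyran-2-one | O=C1C[C@H](c2c(OCc3ccccc3)c(Br)c4c(c2OCc3ccccc3)C[C@H](OCc3ccccc3)[C@@H](c2cc(OCc3ccccc3)c(OCc3ccccc3)c(OCc3ccccc3)c2)O4)[C@@H](O[Si](C)(C)C(C)(C)C)[C@@H](c2cc(OCc3ccccc3)c(OCc3ccccc3)c(OCc3ccccc3)c2)O1 | intermediate
22 | potassium enolate of lactone 21 | [K+].[O-]C1=C[C@H](c2c(OCc3ccccc3)c(Br)c4c(c2OCc3ccccc3)C[C@H](OCc3ccccc3)[C@@H](c2cc(OCc3ccccc3)c(OCc3ccccc3)c(OCc3ccccc3)c2)O4)[C@@H](O[Si](C)(C)C(C)(C)C)[C@@H](c2cc(OCc3ccccc3)c(OCc3ccccc3)c(OCc3ccccc3)c2)O1 | intermediate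
23 | (2R,3R,4R)-3-[(tert-butyldimethylsilyl)oxy]-4-D*-2-Ar-3,4-dihydro-2H-pyran-6-yl diphenyl phosphate | O=P(Oc5ccccc5)(Oc5ccccc5)OC1=C[C@H](c2c(OCc3ccccc3)c(Br)c4c(c2OCc3ccccc3)C[C@H](OCc3ccccc3)[C@@H](c2cc(OCc3ccccc3)c(OCc3ccccc3)c(OCc3ccccc3)c2)O4)[C@@H](O[Si](C)(C)C(C)(C)C)[C@@H](c2cc(OCc3ccccc3)c(OCc3ccccc3)c(OCc3ccccc3)c2)O1 | intermediate
24 | [(2,2-dimethyl-4-oxo-4H-1,3-dioxin-6-yl)methyl]zinc chloride | Cl[Zn]CC1=CC(=O)OC(C)(C)O1 | intermediate
25 | 6-{[(2R,3R,4R)-3-[(tert-butyldimethylsilyl)oxy]-4-D*-2-Ar-3,4-dihydro-2H-pyran-6-yl]methyl}-2,2-dimethyl-4H-1,3-dioxin-4-one | CC1(C)OC(=O)C=C(CC2=C[C@H](c3c(OCc4ccccc4)c(Br)c5c(c3OCc4ccccc4)C[C@H](OCc4ccccc4)[C@@H](c3cc(OCc4ccccc4)c(OCc4ccccc4)c(OCc4ccccc4)c3)O5)[C@@H](O[Si](C)(C)C(C)(C)C)[C@@H](c3cc(OCc4ccccc4)c(OCc4ccccc4)c(OCc4ccccc4)c3)O2)O1 | intermediate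
26 | acylketene: 4-[(2R,3R,4R)-3-(TBS-oxy)-4-D*-2-Ar-3,4-dihydro-2H-pyran-6-yl]-3-oxobut-1-en-1-one | O=C=CC(=O)CC2=C[C@H](c3c(OCc4ccccc4)c(Br)c5c(c3OCc4ccccc4)C[C@H](OCc4ccccc4)[C@@H](c3cc(OCc4ccccc4)c(OCc4ccccc4)c(OCc4ccccc4)c3)O5)[C@@H](O[Si](C)(C)C(C)(C)C)[C@@H](c3cc(OCc4ccccc4)c(OCc4ccccc4)c(OCc4ccccc4)c3)O2 | intermediate
27 | cyclohexadienone tautomer of 28 (7-hydroxy-4a,5-dihydrochromen-5-one, C4a configuration undefined) | CC(C)(C)[Si](C)(C)O[C@@H]1[C@@H](c3c(OCc4ccccc4)c(Br)c5c(c3OCc4ccccc4)C[C@H](OCc4ccccc4)[C@@H](c3cc(OCc4ccccc4)c(OCc4ccccc4)c(OCc4ccccc4)c3)O5)C2C(=O)C=C(O)C=C2O[C@@H]1c1cc(OCc4ccccc4)c(OCc4ccccc4)c(OCc4ccccc4)c1 | intermediate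
28 | (2R,3R)-3-[(tert-butyldimethylsilyl)oxy]-4β-D*-2-Ar-chromane-5,7-diol (2,3-cis, 3,4-trans) | CC(C)(C)[Si](C)(C)O[C@@H]1[C@@H](c3c(OCc4ccccc4)c(Br)c5c(c3OCc4ccccc4)C[C@H](OCc4ccccc4)[C@@H](c3cc(OCc4ccccc4)c(OCc4ccccc4)c(OCc4ccccc4)c3)O5)c2c(O)cc(O)cc2O[C@@H]1c1cc(OCc4ccccc4)c(OCc4ccccc4)c(OCc4ccccc4)c1 | intermediate
29 | (2R,3R)-5,7-bis(benzyloxy)-3-[(tert-butyldimethylsilyl)oxy]-4β-D*-2-Ar-chromane | CC(C)(C)[Si](C)(C)O[C@@H]1[C@@H](c3c(OCc4ccccc4)c(Br)c5c(c3OCc4ccccc4)C[C@H](OCc4ccccc4)[C@@H](c3cc(OCc4ccccc4)c(OCc4ccccc4)c(OCc4ccccc4)c3)O5)c2c(OCc4ccccc4)cc(OCc4ccccc4)cc2O[C@@H]1c1cc(OCc4ccccc4)c(OCc4ccccc4)c(OCc4ccccc4)c1 | intermediate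
30 | (2R,3R)-5,7-bis(benzyloxy)-4β-D*-2-Ar-chroman-3-ol | O[C@@H]1[C@@H](c3c(OCc4ccccc4)c(Br)c5c(c3OCc4ccccc4)C[C@H](OCc4ccccc4)[C@@H](c3cc(OCc4ccccc4)c(OCc4ccccc4)c(OCc4ccccc4)c3)O5)c2c(OCc4ccccc4)cc(OCc4ccccc4)cc2O[C@@H]1c1cc(OCc4ccccc4)c(OCc4ccccc4)c(OCc4ccccc4)c1 | intermediate
31 | 3,4,5-tris(benzyloxy)benzoic acid | OC(=O)c1cc(OCc2ccccc2)c(OCc2ccccc2)c(OCc2ccccc2)c1 | starting material
32 | (2R,3R)-5,7-bis(benzyloxy)-4β-D*-2-Ar-chroman-3-yl 3,4,5-tris(benzyloxy)benzoate | O=C(O[C@@H]1[C@@H](c3c(OCc4ccccc4)c(Br)c5c(c3OCc4ccccc4)C[C@H](OCc4ccccc4)[C@@H](c3cc(OCc4ccccc4)c(OCc4ccccc4)c(OCc4ccccc4)c3)O5)c2c(OCc4ccccc4)cc(OCc4ccccc4)cc2O[C@@H]1c1cc(OCc4ccccc4)c(OCc4ccccc4)c(OCc4ccccc4)c1)c1cc(OCc4ccccc4)c(OCc4ccccc4)c(OCc4ccccc4)c1 | intermediate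
33 | (−)-epigallocatechin 3-O-gallate-(4β→6)-(+)-gallocatechin; (2R,3R,4S) upper unit and (2R,3S) lower unit | O=C(O[C@@H]1[C@@H](c2c(O)cc3c(c2O)C[C@H](O)[C@@H](c2cc(O)c(O)c(O)c2)O3)c2c(O)cc(O)cc2O[C@@H]1c1cc(O)c(O)c(O)c1)c1cc(O)c(O)c(O)c1 | target

## Step count and least certain steps

Total: 18 steps. Longest linear sequence: 13 steps (steps 1–5 and 11–18, from aldehyde 1). The lower-unit branch (steps 6–9) and the dioxinone branch (step 10) join at steps 11 and 13.

**Step 14 (key step).** The most likely failure is that the acylketene is consumed before it closes onto C4a. This could happen by intermolecular acylation of the phenols of the product, by ketene dimerisation, or after hydrolytic opening of the acid-sensitive enol ether by adventitious water. A prototropic shift of the enol ether into conjugation could also slow the closure enough for these processes to win. The fallback abandons the de novo arene and forms the C4–C6 bond by known flavan-4-yl cation chemistry. It sets out from 14. Commercial (−)-epigallocatechin F1 is benzylated at its five phenols (BnBr, K2CO3, DMF) to the penta-O-benzyl ether F2. This is silylated (t-BuMe2SiOTf, 2,6-lutidine) to the 3-O-silyl ether F3 and oxidised at C4 with DDQ in the presence of 2-ethoxyethanol to the 4-(2-ethoxyethoxy) derivative F4. F4 and the C8-blocked nucleophile 14 are then joined with Me3SiOTf in CH2Cl2 at −78 °C. Attack through C6 of ring D, trans to the C3 silyloxy group, gives 29, where the route is rejoined.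

**Step 13.** The zinc dienolate may transmetalate sluggishly or couple through its α-carbon, the ketene acetal phosphate may hydrolyse, and the doubly allylic methylene of the product may isomerise during a slow reaction. The fallback reverses the polarity of the coupling and sets out from 23. Stannylation with Me3SnSnMe3, Pd(PPh3)4 and LiCl in THF gives the cyclic α-alkoxyvinylstannane F5. This is joined to chloride 18 in a Stille coupling (Pd2(dba)3, AsPh3, CuI, THF/DMF) to return to 25.

**Step 11.** The di-ortho-substituted arylcopper species may transfer its aryl group too slowly, which would lead to protonation of the organometallic and recovery of 10, or to erosion of facial selectivity at higher temperature. The fallback avoids the organometallic and sets out from 15 and 10. A reductive Heck hydroarylation (Pd(OAc)2, Et3N, HCO2H, DMF, 60 °C) adds the aryl–palladium species, formed selectively at the C–I bond, to the β-carbon anti to the silyloxy group and reduces the palladium enolate. This returns directly to 21 with no new compound (entered as F0).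

**Step 18.** Hydrogenolysis of the hindered aryl bromide may lag behind debenzylation, and the HBr released may cleave the interflavan bond of the free polyphenol. The pyrogallol rings may also oxidise during work-up. The fallback separates the two events and sets out from 32. Radical debromination with Bu3SnH and AIBN in toluene at 80 °C gives the bromine-free tetradeca-O-benzyl ester F6. This is then hydrogenolysed over Pd(OH)2/C without amine to reach 33.

## Further compounds

F1 | step 14 | (−)-epigallocatechin, (2R,3R) | O[C@@H]1Cc2c(O)cc(O)cc2O[C@@H]1c1cc(O)c(O)c(O)c1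
F2 | step 14 | (2R,3R)-5,7-bis(benzyloxy)-2-[3,4,5-tris(benzyloxy)phenyl]chroman-3-ol | O[C@@H]1Cc2c(OCc3ccccc3)cc(OCc3ccccc3)cc2O[C@@H]1c1cc(OCc3ccccc3)c(OCc3ccccc3)c(OCc3ccccc3)c1
F3 | step 14 | (2R,3R)-5,7-bis(benzyloxy)-3-[(tert-butyldimethylsilyl)oxy]-2-[3,4,5-tris(benzyloxy)phenyl]chromane | CC(C)(C)[Si](C)(C)O[C@@H]1Cc2c(OCc3ccccc3)cc(OCc3ccccc3)cc2O[C@@H]1c1cc(OCc3ccccc3)c(OCc3ccccc3)c(OCc3ccccc3)c1
F4 | step 14 | (2R,3R)-5,7-bis(benzyloxy)-3-[(tert-butyldimethylsilyl)oxy]-4β-(2-ethoxyethoxy)-2-[3,4,5-tris(benzyloxy)phenyl]chromane | CC(C)(C)[Si](C)(C)O[C@@H]1[C@@H](OCCOCC)c2c(OCc3ccccc3)cc(OCc3ccccc3)cc2O[C@@H]1c1cc(OCc3ccccc3)c(OCc3ccccc3)c(OCc3ccccc3)c1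
F5 | step 13 | (2R,3R,4R)-3-[(tert-butyldimethylsilyl)oxy]-4-D*-2-Ar-6-(trimethylstannyl)-3,4-dihydro-2H-pyran | C[Sn](C)(C)C1=C[C@H](c2c(OCc3ccccc3)c(Br)c4c(c2OCc3ccccc3)C[C@H](OCc3ccccc3)[C@@H](c2cc(OCc3ccccc3)c(OCc3ccccc3)c(OCc3ccccc3)c2)O4)[C@@H](O[Si](C)(C)C(C)(C)C)[C@@H](c2cc(OCc3ccccc3)c(OCc3ccccc3)c(OCc3ccccc3)c2)O1
F0 | step 11 | none | none
F6 | step 18 | bromine-free analogue of 32 (tetradeca-O-benzyl epigallocatechin gallate-(4β→6)-gallocatechin) | O=C(O[C@@H]1[C@@H](c3c(OCc4ccccc4)cc5c(c3OCc4ccccc4)C[C@H](OCc4ccccc4)[C@@H](c3cc(OCc4ccccc4)c(OCc4ccccc4)c(OCc4ccccc4)c3)O5)c2c(OCc4ccccc4)cc(OCc4ccccc4)cc2O[C@@H]1c1cc(OCc4ccccc4)c(OCc4ccccc4)c(OCc4ccccc4)c1)c1cc(OCc4ccccc4)c(OCc4ccccc4)c(OCc4ccccc4)c1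
A1 | alternative 1 | trideca-O-benzyl dimer with the lower unit as a (2S)-flav-3-ene, upper unit penta-O-benzyl-epigallocatechin 3-O-(tri-O-benzylgallate) bonded 4β→6 | O=C(O[C@@H]1[C@@H](c4c(OCc9ccccc9)cc5c(c4OCc9ccccc9)C=C[C@@H](c4cc(OCc9ccccc9)c(OCc9ccccc9)c(OCc9ccccc9)c4)O5)c2c(OCc9ccccc9)cc(OCc9ccccc9)cc2O[C@@H]1c1cc(OCc9ccccc9)c(OCc9ccccc9)c(OCc9ccccc9)c1)c1cc(OCc9ccccc9)c(OCc9ccccc9)c(OCc9ccccc9)c1
A2 | alternative 1 | 4β-{2,6-bis(benzyloxy)-4-[(S)-1-(3,4,5-tris(benzyloxy)phenyl)prop-2-yn-1-yloxy]phenyl}-penta-O-benzyl-epigallocatechin 3-O-(tri-O-benzylgallate) | O=C(O[C@@H]1[C@@H](c4c(OCc9ccccc9)cc(O[C@@H](C#C)c5cc(OCc9ccccc9)c(OCc9ccccc9)c(OCc9ccccc9)c5)cc4OCc9ccccc9)c2c(OCc9ccccc9)cc(OCc9ccccc9)cc2O[C@@H]1c1cc(OCc9ccccc9)c(OCc9ccccc9)c(OCc9ccccc9)c1)c1cc(OCc9ccccc9)c(OCc9ccccc9)c(OCc9ccccc9)c1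
A3 | alternative 2 | ring D phenol carrying the 3-O-TBS-penta-O-benzyl-epigallocatechin-4β-yl group at C6, triisopropylsilyl ethers at C5 and C7 and the open (2S,3S)-2-benzyloxy-3-(triethylsilyloxy)-3-Ar-propyl chain at C4a | Oc1cc(O[Si](C(C)C)(C(C)C)C(C)C)c([C@@H]2[C@@H](O[Si](C)(C)C(C)(C)C)[C@@H](c3cc(OCc9ccccc9)c(OCc9ccccc9)c(OCc9ccccc9)c3)Oc3cc(OCc9ccccc9)cc(OCc9ccccc9)c32)c(O[Si](C(C)C)(C(C)C)C(C)C)c1C[C@H](OCc9ccccc9)[C@@H](O[Si](CC)(CC)CC)c1cc(OCc9ccccc9)c(OCc9ccccc9)c(OCc9ccccc9)c1
A4 | alternative 2 | 2-[3-O-TBS-penta-O-benzyl-epigallocatechin-4β-yl]-3-(triisopropylsilyloxy)cyclobut-2-en-1-one | O=C1CC(O[Si](C(C)C)(C(C)C)C(C)C)=C1[C@@H]2[C@@H](O[Si](C)(C)C(C)(C)C)[C@@H](c3cc(OCc9ccccc9)c(OCc9ccccc9)c(OCc9ccccc9)c3)Oc3cc(OCc9ccccc9)cc(OCc9ccccc9)c32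
A5 | alternative 2 | (1S,2S)-2-(benzyloxy)-1-(triethylsilyloxy)-1-Ar-5-(triisopropylsilyloxy)pent-4-yne | CC(C)[Si](C(C)C)(C(C)C)OC#CC[C@H](OCc9ccccc9)[C@@H](O[Si](CC)(CC)CC)c1cc(OCc9ccccc9)c(OCc9ccccc9)c(OCc9ccccc9)c1
A6 | alternative 3 | undeca-O-benzyl dimer with upper C3 tert-butyldimethylsilyl ether (bromine-free analogue of 29) | CC(C)(C)[Si](C)(C)O[C@@H]1[C@@H](c4c(OCc9ccccc9)cc5c(c4OCc9ccccc9)C[C@H](OCc9ccccc9)[C@@H](c4cc(OCc9ccccc9)c(OCc9ccccc9)c(OCc9ccccc9)c4)O5)c2c(OCc9ccccc9)cc(OCc9ccccc9)cc2O[C@@H]1c1cc(OCc9ccccc9)c(OCc9ccccc9)c(OCc9ccccc9)c1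
A7 | alternative 3 | open-chain triad: C2 carbinol with C3 silyl ether, the lower unit and a 2-bromo-4,6-bis(benzyloxy)phenyl group at C4 | CC(C)(C)[Si](C)(C)O[C@H]([C@@H](c4c(OCc9ccccc9)cc5c(c4OCc9ccccc9)C[C@H](OCc9ccccc9)[C@@H](c4cc(OCc9ccccc9)c(OCc9ccccc9)c(OCc9ccccc9)c4)O5)c2c(OCc9ccccc9)cc(OCc9ccccc9)cc2Br)[C@H](O)c1cc(OCc9ccccc9)c(OCc9ccccc9)c(OCc9ccccc9)c1
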